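## Analysis of the target

Target 11 is 3,5-dibromo-2-(2,4-dibromophenoxy)phenol, an achiral diaryl ether in which two benzene rings are joined through one oxygen; there is no stereocentre to set. Ring A carries the free hydroxyl on C1, the ether oxygen on C2 and bromine on C3 and C5, while ring B is bound through C1' and carries bromine on C2' and C4'. The sensitive groups are the phenol, which is acidic, oxidisable and strongly activating toward electrophiles, and four aryl C–Br bonds, which exclude organolithium reagents and make hot copper- or palladium-catalysed ether couplings unsafe. The synthesis is hard for two reasons: the ether oxygen is flanked by three ortho substituents (C1–O and C3–Br on ring A, C2'–Br on ring B), and four bromines must be placed on two rings without positional isomers. The plan rests on ring B: its only substituent besides bromine is the ether oxygen, and C2' and C4' are ortho and para to it, so they are the natural sites of electrophilic substitution of a phenoxy group. Ring A differs: C3 and C5 are ortho and para to the C2 oxygen but meta to the C1 oxygen, so its bromines must be set while the C2 oxygen is a free hydroxyl. Once the C1 oxygen is acylated, the open carbons C4 and C6 are meta to the ether oxygen, adjacent to bromine, and unreactive.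

## Retrosynthetic reasoning

Locants C1–C6 (ring A) and C1'–C6' (ring B) are those of 11 throughout.

**11 ⇒ 10.** The acyl–oxygen bond on the C1 oxygen is cut first. The phenol is released last because a free C1 hydroxyl would send an electrophile to C6 and C4 of ring A. The forward reaction is a mild methanolysis that must leave the C–Br bonds and the diaryl ether alone.

**10 ⇒ 7 + 8.** The C4'–Br and C2'–Br bonds are cut together. They are the only two C–Br bonds of the target that the electronics of the substrate can deliver after the ether exists. Removing them turns ring B into a plain phenyl group, so the hindered ether can be made from the simplest aryl donor. The ring A bromines are not cut at this stage, because they are meta to the C1 oxygen and no late electrophilic step would place them. The forward reaction must brominate ring B twice, passing through the 4'-monobromide 9, leave ring A alone and stop after the second bromine.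

**7 ⇒ 6 ⇒ 4.** The C1 oxygen changes its protecting group: the O–acyl bond is cut, then the O–CH3 bond. A methyl ether is wanted earlier because it survives the strong alkoxide base of the arylation and keeps the two oxygens of ring A distinct. It cannot stay for the bromination, because the oxygen of an aryl methyl ether would activate C4 (para) and C6 (ortho) of ring A about as much as the ether oxygen activates ring B. The forward steps are a Lewis-acid demethylation, which cannot attack the diaryl ether because that oxygen bears no sp3 carbon, and an acetylation.

**4 ⇒ 2 + 3.** The O–C1' bond is cut. The C2 oxygen then comes from a phenol whose hydroxyl also directed the ring A bromines, and ring B comes as the electrophilic phenyl group of the trivalent iodine reagent 3. Aryl transfer from iodine needs no transition metal, so the two C–Br bonds of 2 are not at risk. Substitution by addition–elimination is not possible on an unactivated phenyl ring. A donor that already carries the ring B bromines was weighed at this point. It would have to be made, and it would close a tri-ortho-substituted ether with a weak nucleophile. With 3 the nucleophilic oxygen has only its own two ortho neighbours to contend with, at the price of the protecting-group change above.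

**2 ⇒ 1.** The C3–Br bond, ortho to the hydroxyl of 2, is cut. Compound 1 is a catalogue phenol that already has the C5 bromine para to its hydroxyl. The last bromine can enter ortho to OH (C3) or para to OMe (C4), and a plain electrophilic bromination is not trusted to choose between them. The forward reaction is therefore an amine-mediated bromination that delivers bromine through a hydrogen bond to the hydroxyl and so only to C3.

## Alternatives that were turned down

**Alternative 1:** Ring A is traced to 1,3-dibromobenzene A1 by removing both C–O bonds of ring A and its aromaticity.
- Forward key step: whole cells expressing toluene dioxygenase add two oxygens from air to one face of one C=C bond of A1 and give (1S,2S)-3,5-dibromocyclohexa-3,5-diene-1,2-diol A2. The C2 hydroxyl of A2 would then be arylated and the C1 carbinol oxidised so that the ring re-aromatises.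
- For it: the 1,2-dioxygen, 3,5-dibromo pattern of ring A is fixed in one step from a cheap symmetrical arene with no choice of site for an electrophile. On this point it is stronger than the chosen route, whose step 1 depends on ortho delivery of bromine.
- Against it: the two stereocentres of A2 are made by fermentation and then erased, since 11 is achiral. A2 loses water easily under acid, base or heat and then re-aromatises with only one of its two oxygens. The two allylic hydroxyls must be told apart, and the more hindered one, next to C3–Br, must become a crowded aryl ether by way of a base-sensitive alkoxide.
- Comparison: at least four operations follow the key step, and the risk sits in fragile non-aromatic intermediates. The chosen strategy gives up the built-in ring A pattern but keeps every intermediate aromatic and robust.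

**Alternative 2:** The C2–C3 and C1–C6 bonds of ring A are cut. C3–C6 come from 3,5-dibromo-2H-pyran-2-one A3 and C1–C2 from the borylated ynol ether 2-[(2,4-dibromophenoxy)ethynyl]-4,4,5,5-tetramethyl-1,3,2-dioxaborolane A4.
- Forward key step: a Diels–Alder reaction of A3 with A4 followed by decarboxylative aromatisation gives 2-[3,5-dibromo-2-(2,4-dibromophenoxy)phenyl]-4,4,5,5-tetramethyl-1,3,2-dioxaborolane A5, and oxidation of the C–B bond of A5 would give 11.
- For it: it is convergent and all four bromines arrive in the fragments, so neither ring selectivity nor over-bromination arises. The C1 oxygen needs no protecting group. The regiochemistry is plausible, because the boron-bearing alkyne carbon of A4 is the nucleophilic end and should join C6 of the electron-poor pyrone A3. On these points it is stronger than the chosen route.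
- Against it: A4 is a push–pull ynol ether whose preparation calls for deprotonation of a terminal ynol ether with a strong base beside two aryl C–Br bonds, where halogen–metal exchange and aryne formation compete. A4 is also prone to hydration and polymerisation at the temperatures such cycloadditions need.
- Comparison: both fragments need several steps, so the total exceeds six. The chosen strategy offers purchased benzene rings and only reagent-grade steps that tolerate C–Br bonds.

**Alternative 3:** The C1'–C2' and C5'–C6' bonds of ring B are cut. C2'–C5' come from A3, and C1' and C6' from 1,5-dibromo-2-(ethynyloxy)-3-methoxybenzene A6, the ethynyl ether of 2.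
- Forward key step: a Diels–Alder reaction of A3 with A6 and decarboxylative aromatisation give 1,5-dibromo-2-(2,4-dibromophenoxy)-3-methoxybenzene A7, and demethylation of A7 would give 11.
- For it: the ring B bromines are fixed by A3, no acyl protection is needed, only one step follows the key step, and the expected regiochemistry (terminal alkyne carbon of A6 to C6 of the pyrone) is the right one. On positional certainty for ring B it is stronger than the chosen route.
- Against it: making A6 from 2 takes an O-alkenylation with a chlorinated alkene and a double elimination with strong base, which again conflicts with the aryl bromides. The ynol ether oxygen of A6 is flanked by Br and OMe, and the cycloaddition would build by heat a benzene ring that can be bought as a phenyl group.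
- Comparison: with the preparation of A3 and A6 the count is higher than in the chosen route. The chosen strategy replaces ring construction by a substitution whose regiochemistry is the innate one.

Key step: step 5

Remark on the chemistry: potassium phenoxides formed by deprotonation in steps 2 and 6 are treated as ionised forms of the numbered phenols and carry no numbers of their own.

## Route

**Step 1**
Reactants: 1 4-bromo-2-methoxyphenol
Product: 2 2,4-dibromo-6-methoxyphenol
Conditions: NBS (1.05 equiv), i-Pr2NH (10 mol %), CH2Cl2, 0 °C → rt
Reagents that add atoms: N-bromosuccinimide, O=C1CCC(=O)N1Br
Why: Amine-mediated ortho-bromination of a phenol (electrophilic aromatic substitution): NBS and the amine should form an N-bromoamine that hydrogen-bonds to the hydroxyl and hands bromine to the adjacent free carbon (ring A C3), so the competing carbon para to OMe (ring A C4) is bypassed. In 2 the hydroxyl oxygen is the later C2 ether oxygen, the bromines are the later C3 and C5 bromines and the methoxy oxygen is the later C1 oxygen.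

**Step 2**
Reactants: 2 2,4-dibromo-6-methoxyphenol; 3 diphenyliodonium triflate
Product: 4 1,5-dibromo-3-methoxy-2-phenoxybenzene
Conditions: KOtBu (1.1 equiv), THF, 0 °C; then 3 (1.2 equiv), 40 °C
Reagents that add atoms: none
Why: Metal-free O-arylation of a phenoxide with a diaryliodonium salt: the phenoxide should exchange with triflate at trivalent iodine, and ligand coupling then forms the O–C1' bond and releases iodobenzene. No transition metal is present, so the C–Br bonds are untouched, and this reaction type accepts di-ortho-substituted and halogenated phenols.

**Step 3**
Reactants: 4 1,5-dibromo-3-methoxy-2-phenoxybenzene
Product: 6 3,5-dibromo-2-phenoxyphenol, via aryloxydibromoborane 5 (not isolated)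
Conditions: BBr3 (2.5 equiv), CH2Cl2, −78 °C → rt; then H2O, 0 °C
Reagents that add atoms: boron tribromide, BrB(Br)Br (its boron and two bromines are held only in 5; 6 keeps no atom of it)
Why: Lewis-acid cleavage of an aryl methyl ether: BBr3 should bind the methoxy oxygen, bromide attacks the methyl carbon (SN2) to release bromomethane and leave 5, and water hydrolyses the B–O bond to give 6. The diaryl ether oxygen bears no sp3 carbon and cannot be cleaved this way, and aryl C–Br bonds are inert to BBr3.

**Step 4**
Reactants: 6 3,5-dibromo-2-phenoxyphenol
Product: 7 3,5-dibromo-2-phenoxyphenyl acetate
Conditions: Ac2O (1.5 equiv), pyridine (3 equiv), DMAP (5 mol %), CH2Cl2, rt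
Reagents that add atoms: acetic anhydride, CC(=O)OC(C)=O
Why: DMAP-catalysed O-acylation of a phenol that has only one ortho neighbour beside the hydroxyl, so it should proceed cleanly. The acetyl group ties the C1 oxygen lone pair into a carbonyl, which removes the last strong donor from ring A before bromine is introduced.

**Step 5**
Reactants: 7 3,5-dibromo-2-phenoxyphenyl acetate; 8 bromine
Product: 10 3,5-dibromo-2-(2,4-dibromophenoxy)phenyl acetate, via 4'-monobromide 9 (not isolated)
Conditions: Br2 (2.1 equiv, slow addition), FeBr3 (5 mol %), CH2Cl2, 0 °C → rt, dark
Reagents that add atoms: none
Why: Twofold electrophilic aromatic substitution: FeBr3-polarised bromine should attack ring B at C4', where the σ-complex is stabilised by the lone pair of the ether oxygen, and loss of a proton gives 9. The second equivalent then enters at one of the two equivalent carbons ortho to that oxygen, which becomes C2' of 10. The closest known reaction type is the Lewis-acid-catalysed nuclear bromination of diphenyl ether, which substitutes para first and ortho second. No ring is closed and no stereocentre is formed. The step needs ring B to react in preference to ring A and the reaction to stop after two bromines. Ring A is shielded by its substitution: the acetylated C1 oxygen donates little, its two bromines withdraw, and its only free carbons, C4 and C6, stand meta to the ether oxygen with a bromine next door. Ring A has both positions ortho to the ether oxygen occupied and should twist out of conjugation, so the oxygen lone pair is shared mainly with ring B. A third bromine would have to enter at C6', meta to both new bromines and screened by ring A, or at C3' or C5', meta to the oxygen, so the limited charge of bromine and the low temperature should be enough to stop the reaction at 10.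

**Step 6**
Reactants: 10 3,5-dibromo-2-(2,4-dibromophenoxy)phenyl acetate
Product: 11 3,5-dibromo-2-(2,4-dibromophenoxy)phenol
Conditions: K2CO3 (1.5 equiv), MeOH, rt; then 1 M HCl
Reagents that add atoms: none
Why: Base-mediated transesterification (methanolysis) of an aryl acetate: methoxide formed by K2CO3 should attack the acetyl carbonyl and expel the dibrominated phenoxide, a good leaving group, and acidification returns the phenol. Aryl bromides and the diaryl ether do not react with carbonate in methanol at room temperature.

## Compound list

1 | 4-bromo-2-methoxyphenol | COc1cc(Br)ccc1O | starting material
2 | 2,4-dibromo-6-methoxyphenol | COc1cc(Br)cc(Br)c1O | intermediate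
3 | diphenyliodonium triflate | [O-]S(=O)(=O)C(F)(F)F.c1ccc(cc1)[I+]c1ccccc1 | starting material
4 | 1,5-dibromo-3-methoxy-2-phenoxybenzene | COc1cc(Br)cc(Br)c1Oc1ccccc1 | intermediate
5 | dibromo(3,5-dibromo-2-phenoxyphenoxy)borane | BrB(Br)Oc1cc(Br)cc(Br)c1Oc1ccccc1 | intermediate (not isolated)
6 | 3,5-dibromo-2-phenoxyphenol | Oc1cc(Br)cc(Br)c1Oc1ccccc1 | intermediate
7 | 3,5-dibromo-2-phenoxyphenyl acetate | CC(=O)Oc1cc(Br)cc(Br)c1Oc1ccccc1 | intermediate
8 | bromine | BrBr | starting material
9 | 3,5-dibromo-2-(4-bromophenoxy)phenyl acetate | CC(=O)Oc1cc(Br)cc(Br)c1Oc1ccc(Br)cc1 | intermediate (not isolated)
10 | 3,5-dibromo-2-(2,4-dibromophenoxy)phenyl acetate | CC(=O)Oc1cc(Br)cc(Br)c1Oc1ccc(Br)cc1Br | intermediate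
11 | 3,5-dibromo-2-(2,4-dibromophenoxy)phenol | Oc1cc(Br)cc(Br)c1Oc1ccc(Br)cc1Br | target

## Step count and least certain steps

Total: 6 steps. Longest linear sequence: 6 steps (1 → 2 → 4 → 6 → 7 → 10 → 11); 3 and 8 are purchased.

**Step 5 (key step).** The second substitution, ortho to the crowded ether oxygen on a ring already deactivated by the C4' bromine, should be much slower than the first. The reaction may therefore stall at the monobromide stage or, when pushed, run on to a third substitution on ring B. Loss of the acetyl group under HBr and the Lewis acid would also expose the C1 hydroxyl and open ring A to bromination.
Fallback: the two ring B bromines are brought in with the aryl donor instead of by substitution. The fallback sets out from 2 and returns at 11, replacing steps 2 to 6. 2,4-Dibromo-1-iodobenzene would be oxidised with mCPBA and TsOH in MeCN and the trivalent iodine species captured by 1,3,5-trimethoxybenzene, to give (2,4-dibromophenyl)(2,4,6-trimethoxyphenyl)iodonium 4-methylbenzenesulfonate F1. The potassium salt of 2 (KOtBu, THF or toluene, 40–60 °C) should take the electron-poor dibromophenyl group from F1 and give 1,5-dibromo-2-(2,4-dibromophenoxy)-3-methoxybenzene F2, which is the same methyl ether as A7 but is reached here without building a ring. BBr3 in CH2Cl2 would then demethylate F2 to 11.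

**Step 1.** Ortho delivery may be lost if a background bromination by free bromine, catalysed by traces of HBr, competes with the amine-bound pathway. Bromine would then enter para to OMe, and a second bromination of the product is also possible.
Fallback: the ring A substitution pattern is bought in a dibrominated salicylaldehyde and the C1 oxygen is made by oxidation. The fallback sets out from 3 and returns at 6, replacing steps 1 to 3. Purchased 3,5-dibromo-2-hydroxybenzaldehyde would be O-phenylated with 3 (KOtBu, THF, 40 °C) to 3,5-dibromo-2-phenoxybenzaldehyde F3. Baeyer–Villiger oxidation of F3 (mCPBA, CH2Cl2, rt) should give 3,5-dibromo-2-phenoxyphenyl formate F4 by aryl migration; the weak point of this detour is competing hydride migration, which would lead to the carboxylic acid. Methanolysis of F4 (K2CO3, MeOH) would give 6.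

**Step 2.** Aryl transfer may be incomplete because the phenoxide oxygen is weakly nucleophilic and shielded by Br and OMe. tert-Butoxide may also attack the iodonium salt and consume 3.
Fallback: a Chan–Lam coupling. The fallback sets out from 2 and returns at 4. Phenylboronic acid, Cu(OAc)2, pyridine and 4 Å molecular sieves in CH2Cl2 under air at room temperature should transfer phenyl to the oxygen of 2 through divalent and trivalent copper intermediates. This reaction type tolerates aryl bromides and di-ortho-halogenated phenols.

## Further compounds

F1 | step 5 | (2,4-dibromophenyl)(2,4,6-trimethoxyphenyl)iodonium 4-methylbenzenesulfonate | Cc1ccc(cc1)S(=O)(=O)[O-].COc1cc(OC)c([I+]c2ccc(Br)cc2Br)c(OC)c1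
F2 | step 5 | 1,5-dibromo-2-(2,4-dibromophenoxy)-3-methoxybenzene | COc1cc(Br)cc(Br)c1Oc1ccc(Br)cc1Br
F3 | step 1 | 3,5-dibromo-2-phenoxybenzaldehyde | O=Cc1cc(Br)cc(Br)c1Oc1ccccc1
F4 | step 1 | 3,5-dibromo-2-phenoxyphenyl formate | O=COc1cc(Br)cc(Br)c1Oc1ccccc1
F0 | step 2 | none | none
A1 | alternative 1 | 1,3-dibromobenzene | Brc1cccc(Br)c1
A2 | alternative 1 | (1S,2S)-3,5-dibromocyclohexa-3,5-diene-1,2-diol | O[C@H]1C=C(Br)C=C(Br)[C@H]1O
A3 | alternative 2 | 3,5-dibromo-2H-pyran-2-one | O=C1OC=C(Br)C=C1Br
A4 | alternative 2 | 2-[(2,4-dibromophenoxy)ethynyl]-4,4,5,5-tetramethyl-1,3,2-dioxaborolane | CC1(C)OB(OC1(C)C)C#COc1ccc(Br)cc1Br
A5 | alternative 2 | 2-[3,5-dibromo-2-(2,4-dibromophenoxy)phenyl]-4,4,5,5-tetramethyl-1,3,2-dioxaborolane | CC1(C)OB(OC1(C)C)c1cc(Br)cc(Br)c1Oc1ccc(Br)cc1Br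
A6 | alternative 3 | 1,5-dibromo-2-(ethynyloxy)-3-methoxybenzene | COc1cc(Br)cc(Br)c1OC#C
A7 | alternative 3 | 1,5-dibromo-2-(2,4-dibromophenoxy)-3-methoxybenzene | COc1cc(Br)cc(Br)c1Oc1ccc(Br)cc1Br
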